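Readings and results come from a simulation from invented constants.

A small charge of catalyst, 2.0 mM, worked on a racemate in each flask, and I wanted a quantity that ignored how fast it went.

all flasks: left-handed substrate 0.10 M; right-handed substrate 0.10 M

| flask | solid reagent | protic impurity | catalyst | temperature | remark | time |
|---|---|---|---|---|---|---|
| east | 0.050 M | 0.10 M | 2 mM | 22 °C | run made earlier |  |
| north-west | 0.20 M | 0.10 M | 2 mM | 50 °C | run made earlier |  |
| cedar | 0.100 M | 0.100 M | 2.0 mM | 60 °C |  | 20 h |
| oak | 0.100 M | 0.100 M | 2.0 mM | 35 °C |  | 20 h |
| birch | 0.100 M | 0.100 M | 2.0 mM | 10 °C |  | 20 h |

| run | time / h | left-handed product / % | right-handed product / % | left-handed substrate / % |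
|---|---|---|---|---|
| east | 10.0 | 0 | 0 | 50.3 |
| east | 30.0 | 0.8 | 0 | 48.7 |
| east | 48.0 | 1.8 | 0 | 48.2 |
| east | 72.0 | 3.2 | 0.9 | 46.9 |
| east | 120 | 8.2 | 0 | 42.8 |
| east | 144 | 8.2 | 0.2 | 40.6 |
| north-west | 3.00 | 0 | 0 | 49.3 |
| north-west | 5.00 | 0 | 0 | 50.1 |
| north-west | 8.00 | 0 | 0 | 49.7 |
| north-west | 12.0 | 1.1 | 0.2 | 49.8 |
| north-west | 25.0 | 2.6 | 0 | 47.3 |
| north-west | 40.0 | 4.5 | 0.6 | 44.9 |

(each reading ± 0.5 percentage points)

- the best flask by excess of left-handed product over right-handed product; "all alike" if 1.5 percentage points covers them all (cedar / oak / birch / all alike)
- excess of left-handed product over right-handed product at the end, cedar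
- excess of left-handed product over right-handed product at the end, oak
- excess of left-handed product over right-handed product at the end, birch

- catalyst is single-handed; left-handed substrate and right-handed substrate are mirror images of each other, charged as a racemate, each of them at the stated concentration
- given per volume of solution although it is solid: solid reagent
- the numbers in the tables scatter with a standard deviation of 0.5 percentage points
- on the list of suspects stand: partner + catalyst + left-handed substrate -> catalyst + left-handed product; partner + catalyst + right-handed substrate -> catalyst + right-handed product; solid reagent <-> partner; partner + protic impurity -> quenched reagent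
- at the start none of the solid reagent is in solution
- an excess is the difference of the two amounts in percent of their sum
- an excess is below zero if the other one leads

On the list of suspects both substrates take the same partner and the same catalyst, so these two concentrations cancel in the ratio of the two rates, and with them the delay in dissolving and the loss of partner to the protic impurity. I therefore pooled the readings of both runs: left-handed product summed to 30 percentage points, right-handed to 1.9 points. Their ratio is my reading of s, the selectivity factor, defined as the left-handed rate over the right-handed rate at equal substrate: s = 16.0. The excess is then s minus one over s plus one, 88.2%.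

But why pool? Taken apart, the east run at 22 °C gives 20.2 and the north-west run at 50 °C gives 10.2, which looks like a trend. Yet each run's right-handed sum carries a scatter of 1.2 points, and neither sum stands clear of zero by that much. I read no trend.

The pooled sum is hardly firmer. One standard deviation, 1.7 points, either way puts the excess between 78.6% and 98.7%.

Depletion was the last doubt. The east run's left-handed substrate read 50.3% first and 40.6% last, so the middle of the two stood at 0.904 of the first reading. Dividing s by that figure gave an excess of 89.3%. I committed to that for all three flasks, hence all alike.

The forecast differed: birch best, with 79% for cedar, 86% for oak and 92% for birch, and “Birch should be the most selective”.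

The flasks gave 93.9% for cedar, 93.9% for oak and 93.7% for birch, a spread smaller than the margin, so the verdict is all alike.

    partner + catalyst + left-handed substrate → catalyst + left-handed product (k = 2.10 /M²/min, Ea = 51.0 kJ/mol)
    partner + catalyst + right-handed substrate → catalyst + right-handed product (k = 0.0660 /M²/min, Ea = 50.0 kJ/mol)
    solid reagent ⇌ partner, rate k3*(cs3 - [partner]) while solid is left; crystals form when [partner] > cs3 (solubility = 36.0 mM, k = 2.10 × 10⁻⁴ /min)
    partner + protic impurity → quenched reagent (k = 5.50 × 10⁻⁴ /M/min, Ea = 65.0 kJ/mol)
    (constants at 35 °C)

The constants put s at 31.8 at 35 °C, an excess of 93.9%. I carried my reading s = 16.0 to the neighbouring flask, which was cedar with 8.0 × 10⁻⁴ M of catalyst in place of 2.0 mM. That reckoning holds no catalyst term, so it gave the same 89.3% there, and I expected less product. After 20 h that neighbour held 1.26% left-handed product against cedar's 2.28%, and its excess was 94.0%.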